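**Retrosynthetic overview**
1. Target 21 ⇒ 19: oxirane closed last by SN2 attack of the tertiary alkoxide on the neighbouring secondary mesylate (inversion). 19 ⇒ tetraol 17 + oleoyl chloride (ester on the only primary OH).
2. 17 ⇒ 16 (hydrogenolysis of a C7 chlorine that only blocks one ortho position) ⇒ Fischer indole synthesis: the [3,3]-sigmatropic shift makes C3–C3a from aryl hydrazone 7 and chiral lactol 13.
3. 13 ⇒ trans-aldol lactone 10 (reduction, glycol cleavage) ⇒ acetone + D-glutamic-acid-derived lactone 8, whose stereocentre steers the aldol and is then cut out.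
4. 7 ⇒ aryl bromide 5 + benzophenone hydrazone; 5 ⇒ 1,3-dibromo-2-chlorobenzene + methyl (S)-glycidate (future epoxide carbon) + MeMgBr.
5. Ring order: benzene ring bought; pyrrole ring of the indole in step 6; oxirane in step 9.

Assumption: 1, 2 and the trityl ether 8 of the D-glutamic-acid-derived hydroxymethyl lactone are taken as catalogue chemicals.

**Step 1**
Reactants: 1 1,3-dibromo-2-chlorobenzene; 2 methyl (2S)-oxirane-2-carboxylate
Product: 5 (2S)-1-(3-bromo-2-chlorophenyl)-3-methylbutane-2,3-diol, via aryl Grignard reagent 3 (not isolated), via hydroxy ester magnesium alkoxide 4 (not isolated)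
Conditions: iPrMgCl·LiCl (1.05 equiv), THF, −15 °C; CuI (10 mol %), 2, −40 → −20 °C; MeMgBr (3.5 equiv), −20 °C → rt; aq NH4Cl
Reagents that add atoms: methylmagnesium bromide, C[Mg]Br (two CH3 in 5); isopropylmagnesium chloride–lithium chloride, CC(C)[Mg]Cl.[Li+].[Cl-] (its MgCl is carried only by 3 and 4)
Why: Bromine–magnesium exchange gives the aryl Grignard reagent, which under CuI catalysis opens the glycidate at its CH2 terminus (SN2 epoxide opening that leaves the bought stereocentre untouched) before MeMgBr adds twice to the ester (Grignard addition) to give the tertiary carbinol.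

**Step 2**
Reactants: 5 (2S)-1-(3-bromo-2-chlorophenyl)-3-methylbutane-2,3-diol; 6 benzophenone hydrazone
Product: 7 (2S)-1-{2-chloro-3-[2-(diphenylmethylidene)hydrazin-1-yl]phenyl}-3-methylbutane-2,3-diol
Conditions: Pd(OAc)2 (2 mol %), Xantphos (3 mol %), Cs2CO3 (1.5 equiv), toluene, 100 °C
Reagents that add atoms: none
Why: Buchwald–Hartwig C–N coupling of the hydrazone NH2 at C–Br (C–Cl is left alone with this ligand, and the mild carbonate base tolerates the free diol); no stereocentre is touched.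

**Step 3**
Reactants: 8 (5R)-5-[(triphenylmethoxy)methyl]oxolan-2-one
Product: 10 (3R,5R)-3-(2-hydroxypropan-2-yl)-5-[(triphenylmethoxy)methyl]oxolan-2-one, via lithium enolate 9 (not isolated)
Conditions: LiN(iPr)2 (1.1 equiv), THF, −78 °C; acetone (1.5 equiv), −78 °C; AcOH quench at −78 °C
Reagents that add atoms: acetone, CC(C)=O; lithium diisopropylamide, [Li+].CC(C)[N-]C(C)C (its lithium is carried only by 9)
Why: Aldol addition of the lactone lithium enolate to acetone takes place on the ring face anti to the bulky CH2OTr group at C5, so the bought stereocentre sets C3 as R (3,5-trans), and the cold acidic quench prevents retro-aldol.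

**Step 4**
Reactants: 10 (3R,5R)-3-(2-hydroxypropan-2-yl)-5-[(triphenylmethoxy)methyl]oxolan-2-one
Product: 11 (2S,4R)-2-(2-hydroxypropan-2-yl)-5-(triphenylmethoxy)pentane-1,4-diol
Conditions: LiAlH4 (1.5 equiv), THF, 0 °C → rt; H2O/NaOH work-up
Reagents that add atoms: none
Why: Hydride reduction of the lactone to the diol removes the carbonyl next to the new stereocentre, which is thereby fixed (R becomes S only through the change in CIP priorities).

**Step 5**
Reactants: 11 (2S,4R)-2-(2-hydroxypropan-2-yl)-5-(triphenylmethoxy)pentane-1,4-diol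
Product: 13 (4S)-4-(2-hydroxypropan-2-yl)oxolan-2-ol, via tetraol 12 (not isolated)
Conditions: AcOH/H2O (4:1), 45 °C; then NaIO4 (1.2 equiv), H2O/THF, 0 °C → rt
Reagents that add atoms: none
Why: Acid hydrolysis of the trityl ether frees the only vicinal diol, and Malaprade glycol cleavage excises the controlling carbinol carbon to give an aldehyde that closes to the lactol, whose remaining stereocentre is beta to the aldehyde carbon and cannot epimerise.

**Step 6**
Reactants: 7 (2S)-1-{2-chloro-3-[2-(diphenylmethylidene)hydrazin-1-yl]phenyl}-3-methylbutane-2,3-diol; 13 (4S)-4-(2-hydroxypropan-2-yl)oxolan-2-ol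
Product: 16 (2S)-2-{7-chloro-6-[(2S)-2,3-dihydroxy-3-methylbutyl]-1H-indol-3-yl}-3-methylbutane-1,3-diol, via arylhydrazine 14 (not isolated), via aldehyde arylhydrazone 15 (not isolated)
Conditions: TsOH·H2O (2 equiv), EtOH/H2O (5:1), 75 °C
Reagents that add atoms: none
Why: Fischer indole synthesis, in which hydrazone exchange and tautomerisation to the ene-hydrazine are followed by the [3,3]-sigmatropic shift that forms C3–C3a at the only free ortho position (the other carries Cl, and the reacting carbon is para to the alkyl group), then cyclisation and loss of NH3, with the side-chain stereocentre lying outside the ene-hydrazine and therefore retained.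

**Step 7**
Reactants: 16 (2S)-2-{7-chloro-6-[(2S)-2,3-dihydroxy-3-methylbutyl]-1H-indol-3-yl}-3-methylbutane-1,3-diol
Product: 17 (2S)-2-{6-[(2S)-2,3-dihydroxy-3-methylbutyl]-1H-indol-3-yl}-3-methylbutane-1,3-diol
Conditions: H2 (1 atm), 10% Pd/C, Et3N (2 equiv), MeOH, rt
Reagents that add atoms: none
Why: Palladium-catalysed hydrogenolysis of the aryl C–Cl bond removes the blocking atom while the molecule still has no alkene, ester or epoxide.

**Step 8**
Reactants: 17 (2S)-2-{6-[(2S)-2,3-dihydroxy-3-methylbutyl]-1H-indol-3-yl}-3-methylbutane-1,3-diol; 18 (9Z)-octadec-9-enoyl chloride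
Product: 19 (2S)-2-{6-[(2S)-2,3-dihydroxy-3-methylbutyl]-1H-indol-3-yl}-3-hydroxy-3-methylbutyl (9Z)-octadec-9-enoate
Conditions: 18 (1.05 equiv), 2,4,6-collidine (3 equiv), CH2Cl2/THF, −40 → −20 °C
Reagents that add atoms: none
Why: Kinetically controlled O-acylation (nucleophilic acyl substitution) of the only primary hydroxyl, since the secondary OH sits next to a quaternary carbinol, the other two are tertiary, and the indole N–H is not acylated without a strong base.

**Step 9**
Reactants: 19 (2S)-2-{6-[(2S)-2,3-dihydroxy-3-methylbutyl]-1H-indol-3-yl}-3-hydroxy-3-methylbutyl (9Z)-octadec-9-enoate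
Product: 21 (2S)-2-(6-{[(2R)-3,3-dimethyloxiran-2-yl]methyl}-1H-indol-3-yl)-3-hydroxy-3-methylbutyl (9Z)-octadec-9-enoate, via secondary mesylate 20 (not isolated)
Conditions: MsCl (1.2 equiv), pyridine, CH2Cl2, 0 °C; then DBU (4 equiv), rt
Reagents that add atoms: methanesulfonyl chloride, CS(=O)(=O)Cl (its atoms are carried only by 20)
Why: Sulfonylation picks the only secondary hydroxyl, and intramolecular Williamson-type SN2 displacement by the adjacent tertiary alkoxide closes the oxirane with inversion (2S carbinol becomes 2R epoxide carbon) under a non-nucleophilic base that spares the oleate.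

**Compound list**
1 | 1,3-dibromo-2-chlorobenzene | Clc1c(Br)cccc1Br | starting material
2 | methyl (2S)-oxirane-2-carboxylate (methyl (S)-glycidate) | COC(=O)[C@@H]1CO1 | starting material
3 | (3-bromo-2-chlorophenyl)magnesium chloride | Cl[Mg]c1cccc(Br)c1Cl | intermediate (not isolated)
4 | chloromagnesium alkoxide of methyl (2S)-3-(3-bromo-2-chlorophenyl)-2-hydroxypropanoate | COC(=O)[C@@H](O[Mg]Cl)Cc1cccc(Br)c1Cl | intermediate (not isolated)
5 | (2S)-1-(3-bromo-2-chlorophenyl)-3-methylbutane-2,3-diol | CC(C)(O)[C@@H](O)Cc1cccc(Br)c1Cl | intermediate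
6 | benzophenone hydrazone | NN=C(c1ccccc1)c1ccccc1 | starting material
7 | (2S)-1-{2-chloro-3-[2-(diphenylmethylidene)hydrazin-1-yl]phenyl}-3-methylbutane-2,3-diol | CC(C)(O)[C@@H](O)Cc1cccc(NN=C(c2ccccc2)c2ccccc2)c1Cl | intermediate
8 | (5R)-5-[(triphenylmethoxy)methyl]oxolan-2-one | O=C1O[C@@H](COC(c2ccccc2)(c2ccccc2)c2ccccc2)CC1 | starting material
9 | lithium (5R)-5-[(triphenylmethoxy)methyl]-4,5-dihydrofuran-2-olate (lithium enolate of 8) | [Li+].[O-]C1=CC[C@H](COC(c2ccccc2)(c2ccccc2)c2ccccc2)O1 | intermediate (not isolated)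
10 | (3R,5R)-3-(2-hydroxypropan-2-yl)-5-[(triphenylmethoxy)methyl]oxolan-2-one (3,5-trans) | O=C1O[C@@H](COC(c2ccccc2)(c2ccccc2)c2ccccc2)C[C@@H]1C(C)(C)O | intermediate
11 | (2S,4R)-2-(2-hydroxypropan-2-yl)-5-(triphenylmethoxy)pentane-1,4-diol | OC[C@H](C[C@@H](O)COC(c1ccccc1)(c1ccccc1)c1ccccc1)C(C)(C)O | intermediate
12 | (2R,4S)-4-(2-hydroxypropan-2-yl)pentane-1,2,5-triol | OC[C@H](C[C@@H](O)CO)C(C)(C)O | intermediate (not isolated)
13 | (4S)-4-(2-hydroxypropan-2-yl)oxolan-2-ol (lactol, both anomers; ring form of (3S)-4-hydroxy-3-(hydroxymethyl)-4-methylpentanal) | OC1C[C@@H](CO1)C(C)(C)O | intermediate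
14 | (2S)-1-(2-chloro-3-hydrazinylphenyl)-3-methylbutane-2,3-diol | CC(C)(O)[C@@H](O)Cc1cccc(NN)c1Cl | intermediate (not isolated)
15 | (2S)-1-(2-chloro-3-{2-[(3S)-4-hydroxy-3-(hydroxymethyl)-4-methylpentylidene]hydrazin-1-yl}phenyl)-3-methylbutane-2,3-diol | CC(C)(O)[C@@H](O)Cc1cccc(NN=CC[C@@H](CO)C(C)(C)O)c1Cl | intermediate (not isolated)
16 | (2S)-2-{7-chloro-6-[(2S)-2,3-dihydroxy-3-methylbutyl]-1H-indol-3-yl}-3-methylbutane-1,3-diol | CC(C)(O)[C@@H](O)Cc1ccc2c(c1Cl)[nH]cc2[C@@H](CO)C(C)(C)O | intermediate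
17 | (2S)-2-{6-[(2S)-2,3-dihydroxy-3-methylbutyl]-1H-indol-3-yl}-3-methylbutane-1,3-diol | CC(C)(O)[C@@H](O)Cc1ccc2c(c1)[nH]cc2[C@@H](CO)C(C)(C)O | intermediate
18 | (9Z)-octadec-9-enoyl chloride (oleoyl chloride) | CCCCCCCC/C=C\CCCCCCCC(Cl)=O | starting material
19 | (2S)-2-{6-[(2S)-2,3-dihydroxy-3-methylbutyl]-1H-indol-3-yl}-3-hydroxy-3-methylbutyl (9Z)-octadec-9-enoate | CCCCCCCC/C=C\CCCCCCCC(=O)OC[C@H](c1c[nH]c2cc(C[C@H](O)C(C)(C)O)ccc12)C(C)(C)O | intermediate
20 | (2S)-2-{6-[(2S)-3-hydroxy-2-(methanesulfonyloxy)-3-methylbutyl]-1H-indol-3-yl}-3-hydroxy-3-methylbutyl (9Z)-octadec-9-enoate | CCCCCCCC/C=C\CCCCCCCC(=O)OC[C@H](c1c[nH]c2cc(C[C@H](OS(C)(=O)=O)C(C)(C)O)ccc12)C(C)(C)O | intermediate (not isolated)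
21 | (2S)-2-(6-{[(2R)-3,3-dimethyloxiran-2-yl]methyl}-1H-indol-3-yl)-3-hydroxy-3-methylbutyl (9Z)-octadec-9-enoate | CCCCCCCC/C=C\CCCCCCCC(=O)OC[C@H](c1c[nH]c2cc(C[C@H]3OC3(C)C)ccc12)C(C)(C)O | target

**Step count and risks**
Total steps: 9. Longest linear sequence: 7 (steps 3 to 9, from lactone 8).

Most likely to fail, with fallbacks:

Step 6. The chlorine that blocks C7 also slows the [3,3] shift, so the acid and heat needed may ionise the tertiary carbinol next to the indol-3-yl methine (elimination, or loss of the stereocentre by hydride shift). The fallback gives up the blocking atom instead of forcing the acid. It sets out from 2: bought 1-bromo-3-iodobenzene (Brc1cccc(I)c1) is taken through the protocol of step 1, by iodine–magnesium exchange to (3-bromophenyl)magnesium chloride F1, CuI-catalysed opening of 2 to the chloromagnesium alkoxide of methyl (2S)-3-(3-bromophenyl)-2-hydroxypropanoate F2, and MeMgBr addition to (2S)-1-(3-bromophenyl)-3-methylbutane-2,3-diol F3. Coupling with 6 as in step 2 gives (2S)-1-{3-[2-(diphenylmethylidene)hydrazin-1-yl]phenyl}-3-methylbutane-2,3-diol F4. F4 and 13 are then heated with less acid (TsOH·H2O 1.2 equiv, EtOH/H2O, 50–55 °C), passing through (2S)-1-(3-hydrazinylphenyl)-3-methylbutane-2,3-diol F5 and (2S)-1-(3-{2-[(3S)-4-hydroxy-3-(hydroxymethyl)-4-methylpentylidene]hydrazin-1-yl}phenyl)-3-methylbutane-2,3-diol F6. The unhindered ring rearranges under these conditions and gives 17 directly, together with its regioisomer (2S)-2-{4-[(2S)-2,3-dihydroxy-3-methylbutyl]-1H-indol-3-yl}-3-methylbutane-1,3-diol F7 (expected about 2:1 in favour of 17), which is removed by chromatography. The route is rejoined at 17 and step 7 is dropped.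

Step 1. The hindered ortho-chloroaryl Grignard reagent may attack the ester of 2 instead of the epoxide, or the one-pot MeMgBr stage may give mixtures. The fallback reverses the order of the two C–C bond formations so that the aryl nucleophile only meets an ester-free epoxide. It sets out from 2: MeMgCl (2.1 equiv, THF, −78 °C) first converts the ester into 2-[(2S)-oxiran-2-yl]propan-2-ol F8, kept in solution as its magnesium alkoxide. Grignard reagent 3 and CuI (10 mol %) are then added at −30 °C, and opening of the terminal epoxide carbon gives 5, where the route is rejoined.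

Step 8. The acylation may not separate the primary from the secondary hydroxyl cleanly, and step 9 must then close the epoxide next to an ester. The fallback makes the epoxide first and esterifies last. It sets out from 17: TBSCl and imidazole (DMF, 0 °C) silylate only the primary hydroxyl to give (2S)-1-(3-{(2S)-1-[(tert-butyldimethylsilyl)oxy]-3-hydroxy-3-methylbutan-2-yl}-1H-indol-6-yl)-3-methylbutane-2,3-diol F9. MsCl in pyridine gives (2S)-1-(3-{(2S)-1-[(tert-butyldimethylsilyl)oxy]-3-hydroxy-3-methylbutan-2-yl}-1H-indol-6-yl)-3-hydroxy-3-methylbutan-2-yl methanesulfonate F10, which K2CO3 in MeOH closes to (3S)-4-[(tert-butyldimethylsilyl)oxy]-3-(6-{[(2R)-3,3-dimethyloxiran-2-yl]methyl}-1H-indol-3-yl)-2-methylbutan-2-ol F11. Bu4NF in THF frees (2S)-2-(6-{[(2R)-3,3-dimethyloxiran-2-yl]methyl}-1H-indol-3-yl)-3-methylbutane-1,3-diol F12, and oleic acid with EDC and DMAP (CH2Cl2, 0 °C) esterifies its only primary hydroxyl, arriving at 21.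

**Further compounds**
F1 | step 6 | (3-bromophenyl)magnesium chloride | Cl[Mg]c1cccc(Br)c1
F2 | step 6 | chloromagnesium alkoxide of methyl (2S)-3-(3-bromophenyl)-2-hydroxypropanoate | COC(=O)[C@@H](O[Mg]Cl)Cc1cccc(Br)c1
F3 | step 6 | (2S)-1-(3-bromophenyl)-3-methylbutane-2,3-diol | CC(C)(O)[C@@H](O)Cc1cccc(Br)c1
F4 | step 6 | (2S)-1-{3-[2-(diphenylmethylidene)hydrazin-1-yl]phenyl}-3-methylbutane-2,3-diol | CC(C)(O)[C@@H](O)Cc1cccc(NN=C(c2ccccc2)c2ccccc2)c1
F5 | step 6 | (2S)-1-(3-hydrazinylphenyl)-3-methylbutane-2,3-diol | CC(C)(O)[C@@H](O)Cc1cccc(NN)c1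
F6 | step 6 | (2S)-1-(3-{2-[(3S)-4-hydroxy-3-(hydroxymethyl)-4-methylpentylidene]hydrazin-1-yl}phenyl)-3-methylbutane-2,3-diol | CC(C)(O)[C@@H](O)Cc1cccc(NN=CC[C@@H](CO)C(C)(C)O)c1
F7 | step 6 | (2S)-2-{4-[(2S)-2,3-dihydroxy-3-methylbutyl]-1H-indol-3-yl}-3-methylbutane-1,3-diol | CC(C)(O)[C@@H](O)Cc1cccc2[nH]cc([C@@H](CO)C(C)(C)O)c12
F8 | step 1 | 2-[(2S)-oxiran-2-yl]propan-2-ol | CC(C)(O)[C@@H]1CO1
F9 | step 8 | (2S)-1-(3-{(2S)-1-[(tert-butyldimethylsilyl)oxy]-3-hydroxy-3-methylbutan-2-yl}-1H-indol-6-yl)-3-methylbutane-2,3-diol | CC(C)(O)[C@@H](O)Cc1ccc2c(c1)[nH]cc2[C@@H](CO[Si](C)(C)C(C)(C)C)C(C)(C)O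
F10 | step 8 | (2S)-1-(3-{(2S)-1-[(tert-butyldimethylsilyl)oxy]-3-hydroxy-3-methylbutan-2-yl}-1H-indol-6-yl)-3-hydroxy-3-methylbutan-2-yl methanesulfonate | CC(C)(O)[C@@H](OS(C)(=O)=O)Cc1ccc2c(c1)[nH]cc2[C@@H](CO[Si](C)(C)C(C)(C)C)C(C)(C)O
F11 | step 8 | (3S)-4-[(tert-butyldimethylsilyl)oxy]-3-(6-{[(2R)-3,3-dimethyloxiran-2-yl]methyl}-1H-indol-3-yl)-2-methylbutan-2-ol | CC1(C)O[C@@H]1Cc1ccc2c(c1)[nH]cc2[C@@H](CO[Si](C)(C)C(C)(C)C)C(C)(C)O
F12 | step 8 | (2S)-2-(6-{[(2R)-3,3-dimethyloxiran-2-yl]methyl}-1H-indol-3-yl)-3-methylbutane-1,3-diol | CC1(C)O[C@@H]1Cc1ccc2c(c1)[nH]cc2[C@@H](CO)C(C)(C)O
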